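The closed, stirred vessel holds one charge, read at two times: teal early, grey late.

| setting | eta | gamma | grey | teal |
|---|---|---|---|---|
| free monomer | 0.022 M | 0.022 M | 0.022 M | 0.022 M |
| transfer agent | 6.6 mM | 6.6 mM | 6.60 mM | 6.60 mM |
| protic impurity | 2.9 mM | 6.6 mM | 4.40 mM | 4.40 mM |
| pre-initiator | 0.5 mol% | 0.5 mol% | 0.5 mol% | 0.5 mol% |
| remark | run made earlier | run made earlier |  |  |
| time |  |  | 8.0 h | 2.0 h |

| run | time / h | monomer in chains / % |
|---|---|---|
| eta | 1.50 | 6.4 |
| eta | 3.00 | 22.4 |
| eta | 5.00 | 45.1 |
| eta | 6.00 | 57.2 |
| gamma | 1.50 | 4.6 |
| gamma | 3.00 | 20.5 |
| gamma | 5.00 | 39.6 |
| gamma | 6.00 | 47.9 |

(standard deviation of a reading: 1 percentage point)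

* which of the two ends with the longer chains by the average number of monomer units in a chain (chains begun, living or dead) ("neither" if they lie within 10%) (grey / teal / neither)
* average number of monomer units in a chain (chains begun, living or dead) at the end, grey
* average number of monomer units in a chain (chains begun, living or dead) at the end, teal

- the average divides the monomer in chains by the number of chains begun, living and dead together
- the earlier runs were read with a standard deviation of 1 percentage point
- steps that have been proposed: pre-initiator -> initiator; free monomer + living end -> monomer in chains + living end; free monomer + initiator -> living end + monomer in chains; protic impurity + free monomer -> quenched substrate; living end + transfer agent -> dead chain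
- the earlier runs do not show the number of chains; that part of a forecast is a guess

Take the main step first. Each chain starts from one pre-initiator, and no proposed step returns initiator, so chains begun cannot pass 0.110 mM, the chain budget, which is the charged pre-initiator as a concentration. Transfer agent stands in far greater amount, but it turns living ends into dead chains, which still count as chains begun, so the budget stays. Monomer in chains divided by the budget is therefore a floor on the length, 200 for a charge wholly in chains.

Now add the protic impurity. It can take up to 20.0% of the free monomer, leaving room for 80.0%, and gamma does trail eta, with less in chains at 6.00 h. Placing this charge 40.5% of the way from eta to gamma gives 42.9% in chains at 5.00 h and 53.4% at 6.00 h. If the unfilled room keeps shrinking by that hour's factor, grey holds 66.4%. A straight line between the first two readings gives teal 11.0%. The floors are then 133 for grey and 22.0 for teal.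

Last comes the opening of pre-initiator and the start of chains from the initiator it gives, which lifts each length above its floor by the inverse of the share of the budget begun as chains, living and dead together. The runs do not show that share. Yet if chains begin no faster late than early, teal's share is at least 25.0% of grey's and at most equal to it, so grey's length is between 1.51 and 6.04 times teal's. This reckoning therefore puts grey longer and gives no single length.

The forecast also says grey, with 175 for grey and 80 for teal, on the grounds: “I guess about 25–30% activated at 2 h and about 75% at 8 h”.

The flask gives 173 for grey and 70.7 for teal, so grey ends longer by a factor of 2.45.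

    pre-initiator → initiator (k = 5.77 × 10⁻⁵ s⁻¹)
    free monomer + living end → monomer in chains + living end, rate k2*[living end]*[free monomer] (k = 1.11 M⁻¹ s⁻¹)
    free monomer + initiator → living end + monomer in chains (k = 0.0430 M⁻¹ s⁻¹)
    protic impurity + free monomer → quenched substrate (k = 0.00483 M⁻¹ s⁻¹)
    living end + transfer agent → dead chain (kL = 0.00173 M⁻¹ s⁻¹)

Left for 20.0 h, teal reaches 183, and grey left for 80.0 h reaches 182. The same charge read at 3.0 h has 21.0% of the free monomer in chains, which over the chain budget is a floor of 42.0. Its length is 102, so chains begun stand at 41.4% of the budget.

The data are simulated for substances that don't exist, and the scatter is random.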